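**Retrosynthetic overview**

1. Last come global O-debenzylation and the interflavan bond C4 (ring C, upper unit)–C8 (ring D, lower unit), made from a catechin-derived flavan-4-yl cation and protected epigallocatechin gallate; before that the gallate ester (ring G).
2. The cis-(2R,3R) carbinol of the lower unit comes from a racemic flavan-3-one by asymmetric transfer hydrogenation with dynamic kinetic resolution; the ketone comes from a 3-alkoxy-4H-chromene (its enol ether).
3. Key disconnection: pyran ring F is closed by a one-pot [3+3] union of an α-alkoxy aryl ketone (ring E part) with a 2-bromobenzyl chloride (ring D part), forming C3–C4 by enolate C-benzylation and O1–C8a by copper-mediated enolate O-arylation.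
4. Enabling feature: in ring F, O1 and the C3 oxygen sit on adjacent carbons C2 and C3, and C2 carries aryl ring E, so at the ketone level O1–C2–C3 is an ambident enolate (C3 and O1 nucleophilic); on ring D the C5 and C7 oxygens are ortho/para to the C4 benzylic carbon (reactive halide) but meta to C8a (ordinary C–Br bond for O-arylation).
5. Ring order: rings D, E, G and the whole upper unit (rings A, C, B, from (+)-catechin) are bought; ring F is the only ring made.

Key step: step 7

Remark: flavan numbering is used within each unit (upper unit rings A/C/B, lower unit rings D/F/E, galloyl ring G); the C4 configuration of electrophile 19 is of no consequence because C4 is ionised in step 13.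

**Route**

Step 1
Reactants: 1 5-bromoresorcinol (5-bromobenzene-1,3-diol)
Product: 2 1-bromo-3,5-bis(benzyloxy)benzene
Conditions: BnBr (2.2 equiv), K2CO3, DMF, 60 °C
Reagents that add atoms: benzyl bromide, BrCc1ccccc1
Why: Williamson etherification of both phenols; no stereocentre is involved.

Step 2
Reactants: 2 1-bromo-3,5-bis(benzyloxy)benzene
Product: 4 2-bromo-4,6-bis(benzyloxy)benzaldehyde, via aryl iminium salt 3 (not isolated)
Conditions: POCl3, DMF, 0 → 70 °C; then aq NaOH, 0 °C
Reagents that add atoms: N,N-dimethylformamide, CN(C)C=O; water, O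
Why: Vilsmeier–Haack formylation should go to the position para to one benzyloxy group and ortho to the other (next to Br) rather than to the more hindered position between the two ethers, as is usual for 1-bromo-3,5-dialkoxybenzenes.

Step 3
Reactants: 4 2-bromo-4,6-bis(benzyloxy)benzaldehyde
Product: 5 [2-bromo-4,6-bis(benzyloxy)phenyl]methanol
Conditions: NaBH4, THF/MeOH, 0 °C
Reagents that add atoms: none
Why: Borohydride reduction of an aryl aldehyde; the aryl bromide and benzyl ethers are inert.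

Step 4
Reactants: 5 [2-bromo-4,6-bis(benzyloxy)phenyl]methanol
Product: 6 2-bromo-4,6-bis(benzyloxy)benzyl chloride
Conditions: N-chlorosuccinimide, PPh3, THF, −20 → 0 °C; filtered through a short silica pad and used the same day
Reagents that add atoms: N-chlorosuccinimide, O=C1CCC(=O)N1Cl
Why: Appel-type chlorination under neutral conditions, chosen because the ortho/para-dialkoxybenzyl chloride is acid-sensitive and should not be stored.

Step 5
Reactants: 7 3,4,5-tris(benzyloxy)benzoic acid
Product: 9 2-diazo-1-[3,4,5-tris(benzyloxy)phenyl]ethanone, via acid chloride 8 (not isolated)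
Conditions: (COCl)2, DMF (cat.), CH2Cl2, 0 °C → rt; evaporate; Me3SiCHN2 (2 equiv), THF/MeCN, 0 °C
Reagents that add atoms: trimethylsilyldiazomethane, C[Si](C)(C)C=[N+]=[N-]
Why: Acyl chloride formation followed by acylation of trimethylsilyldiazomethane with loss of Me3SiCl (Arndt–Eistert-type diazoketone synthesis).

Step 6
Reactants: 9 2-diazo-1-[3,4,5-tris(benzyloxy)phenyl]ethanone
Product: 10 2-[2-(trimethylsilyl)ethoxy]-1-[3,4,5-tris(benzyloxy)phenyl]ethanone
Conditions: Rh2(OAc)4 (1 mol %), Me3SiCH2CH2OH (3 equiv), CH2Cl2, rt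
Reagents that add atoms: 2-(trimethylsilyl)ethanol, C[Si](C)(C)CCO
Why: Rhodium-carbenoid O–H insertion of an α-diazoketone into an alcohol gives the α-alkoxy ketone; its non-migrating, fluoride-labile ether is the oxygen that becomes the C3 oxygen of ring F.

Step 7
Reactants: 10 2-[2-(trimethylsilyl)ethoxy]-1-[3,4,5-tris(benzyloxy)phenyl]ethanone; 6 2-bromo-4,6-bis(benzyloxy)benzyl chloride
Product: 12 5,7-bis(benzyloxy)-2-[3,4,5-tris(benzyloxy)phenyl]-3-[2-(trimethylsilyl)ethoxy]-4H-chromene, via benzylated ketone 11 (not isolated)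
Conditions: LiN(SiMe3)2 (1.05 equiv), THF/DMPU, −78 °C; add 6, −78 → 0 °C; then CuI (10 mol %), 3,4,7,8-tetramethyl-1,10-phenanthroline (20 mol %), NaOtBu (1.3 equiv), toluene, 90 °C, same flask
Reagents that add atoms: none
Why: Proposed new method: the chelated lithium (Z)-enolate of 10 is C-benzylated at C3 by the ortho/para-dialkoxy-activated benzylic chloride 6 (SN2), then tert-butoxide regenerates the enolate of 11 and its oxygen (the future O1) is joined to C8a by Ullmann-type O-arylation (oxidative addition of the C8a–Br bond to a monovalent copper enolate, then C–O reductive elimination). The closest known reaction type is the CuI-catalysed domino C-benzylation/intramolecular O-arylation of 1,3-dicarbonyl compounds with 2-bromobenzyl bromides to 4H-chromenes, together with copper- and palladium-catalysed intramolecular O-arylation of simple ketone enolates; new here is a non-stabilised α-alkoxy aryl ketone as the bis-nucleophile. Ring F closes as a six-membered ring by O-attack on the ring D carbon C8a, the only mode available because C-arylation at C3 would give a benzocyclobutene. No stereocentre is created, since C2=C3 is an enol ether double bond and C2 and C3 are set in step 9. The step needs C- over O-benzylation and mono-alkylation, which the lithium enolate in THF and the hindered tertiary C3 of 11 should secure, and it needs the two halides to react in order, which follows from the ring D oxygens being ortho/para to the benzylic carbon but meta to C8a, whose C–Br bond stays inert until copper and heat are applied. Migration of the double bond from C2=C3 to C3=C4 would be harmless because both enol ethers give the same ketone in step 8.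

Step 8
Reactants: 12 5,7-bis(benzyloxy)-2-[3,4,5-tris(benzyloxy)phenyl]-3-[2-(trimethylsilyl)ethoxy]-4H-chromene
Product: 14 racemic 5,7-bis(benzyloxy)-2-[3,4,5-tris(benzyloxy)phenyl]chroman-3-one, via ammonium enolate 13 (not isolated)
Conditions: Bu4NF (1.5 equiv), THF, 0 °C → rt, argon; then AcOH, 0 °C; used without storage
Reagents that add atoms: none
Why: Fluoride-induced fragmentation of the 2-(trimethylsilyl)ethyl ether (attack at silicon, loss of ethylene, enolate as leaving group) releases the enolate, which is protonated at C2 to the 3-ketone; because no acid is present, C3 is never protonated and the isomeric C2-ketone manifold is avoided, and the ketone is racemic at C2 on purpose.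

Step 9
Reactants: 14 racemic 5,7-bis(benzyloxy)-2-[3,4,5-tris(benzyloxy)phenyl]chroman-3-one
Product: 15 (2R,3R)-5,7-bis(benzyloxy)-2-[3,4,5-tris(benzyloxy)phenyl]chroman-3-ol (penta-O-benzyl-(−)-epigallocatechin)
Conditions: RuCl(p-cymene)[(R,R)-TsDPEN] (2 mol %), HCO2H/Et3N (1:1), EtOAc, 35 °C, argon
Reagents that add atoms: none
Why: Noyori–Ikariya asymmetric transfer hydrogenation with dynamic kinetic resolution: C2–H (α to the ketone, benzylic to ring E, α to O1) epimerises quickly in the amine-rich medium, hydride is delivered anti to ring E to give the cis carbinol, C3 (R) is set by the catalyst and C2 (R) through the resolution; the (R,R) ligand is assigned by analogy with aryl ketones, and the (S,S) ligand is used if the sense proves opposite.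

Step 10
Reactants: 15 penta-O-benzyl-(−)-epigallocatechin; 7 3,4,5-tris(benzyloxy)benzoic acid
Product: 16 (2R,3R)-5,7-bis(benzyloxy)-2-[3,4,5-tris(benzyloxy)phenyl]chroman-3-yl 3,4,5-tris(benzyloxy)benzoate (octa-O-benzyl-epigallocatechin gallate)
Conditions: DCC, DMAP, CH2Cl2, rt
Reagents that add atoms: none
Why: Steglich esterification of the axial C3 hydroxyl; no stereocentre is touched.

Step 11
Reactants: 17 (+)-catechin
Product: 18 (2R,3S)-5,7-bis(benzyloxy)-2-[3,4-bis(benzyloxy)phenyl]chroman-3-ol (5,7,3',4'-tetra-O-benzylcatechin)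
Conditions: BnBr (4.2 equiv), K2CO3, DMF, rt
Reagents that add atoms: benzyl bromide, BrCc1ccccc1
Why: Williamson etherification of the four phenols, which are far more acidic than the C3 alcohol, so the latter stays free.

Step 12
Reactants: 18 5,7,3',4'-tetra-O-benzylcatechin
Product: 19 (2R,3S,4S)-5,7-bis(benzyloxy)-2-[3,4-bis(benzyloxy)phenyl]-4-(2-ethoxyethoxy)chroman-3-ol
Conditions: DDQ (2 equiv), HOCH2CH2OEt, CH2Cl2, rt
Reagents that add atoms: 2-ethoxyethanol, CCOCCO
Why: DDQ abstracts hydride from the electron-rich benzylic C4 and the ring A-stabilised cation is trapped by the alcohol (benzylic oxidative etherification), expected cis to the C3 hydroxyl; this centre is erased in step 13.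

Step 13
Reactants: 19 4-(2-ethoxyethoxy)-tetra-O-benzylcatechin; 16 octa-O-benzyl-epigallocatechin gallate (3 equiv, surplus recovered)
Product: 20 dodeca-O-benzyl catechin-(4α→8)-epigallocatechin 3-O-gallate
Conditions: TMSOTf (0.2 equiv), CH2Cl2, −78 °C; quench with Et3N
Reagents that add atoms: none
Why: Lewis-acid ionisation of the 4-alkoxy group gives the flavan-4-yl cation, which is attacked by C8 of ring D of 16 (Friedel–Crafts-type interflavan coupling, C8 being the usual site for benzylated flavan-3-ols); attack anti to the C3 oxygen substituent on the 2,3-trans half-chair sets upper C4 as S (3,4-trans, 4α), and excess 16 suppresses oligomerisation.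

Step 14
Reactants: 20 dodeca-O-benzyl catechin-(4α→8)-epigallocatechin 3-O-gallate
Product: 21 catechin-(4α→8)-epigallocatechin 3-O-gallate (CNP0246304.1)
Conditions: H2 (1 atm), Pd(OH)2/C, THF/MeOH/H2O, rt
Reagents that add atoms: none
Why: Hydrogenolysis of the twelve benzyl ethers; the ester, the interflavan bond and all five stereocentres are expected to be untouched.

**Compound list**

1 | 5-bromoresorcinol | Oc1cc(O)cc(Br)c1 | starting material
2 | 1-bromo-3,5-bis(benzyloxy)benzene | Brc1cc(OCc2ccccc2)cc(OCc2ccccc2)c1 | intermediate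
3 | [2-bromo-4,6-bis(benzyloxy)phenyl]methylidene(dimethyl)iminium dichlorophosphate | C[N+](C)=Cc1c(Br)cc(OCc2ccccc2)cc1OCc1ccccc1.[O-]P(=O)(Cl)Cl | intermediate (not isolated)
4 | 2-bromo-4,6-bis(benzyloxy)benzaldehyde | O=Cc1c(Br)cc(OCc2ccccc2)cc1OCc1ccccc1 | intermediate
5 | [2-bromo-4,6-bis(benzyloxy)phenyl]methanol | OCc1c(Br)cc(OCc2ccccc2)cc1OCc1ccccc1 | intermediate
6 | 2-bromo-4,6-bis(benzyloxy)benzyl chloride | ClCc1c(Br)cc(OCc2ccccc2)cc1OCc1ccccc1 | intermediate
7 | 3,4,5-tris(benzyloxy)benzoic acid | OC(=O)c1cc(OCc2ccccc2)c(OCc2ccccc2)c(OCc2ccccc2)c1 | starting material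
8 | 3,4,5-tris(benzyloxy)benzoyl chloride | ClC(=O)c1cc(OCc2ccccc2)c(OCc2ccccc2)c(OCc2ccccc2)c1 | intermediate (not isolated)
9 | 2-diazo-1-[3,4,5-tris(benzyloxy)phenyl]ethanone | [N-]=[N+]=CC(=O)c1cc(OCc2ccccc2)c(OCc2ccccc2)c(OCc2ccccc2)c1 | intermediate
10 | 2-[2-(trimethylsilyl)ethoxy]-1-[3,4,5-tris(benzyloxy)phenyl]ethanone | C[Si](C)(C)CCOCC(=O)c1cc(OCc2ccccc2)c(OCc2ccccc2)c(OCc2ccccc2)c1 | intermediate
11 | racemic 3-[2-bromo-4,6-bis(benzyloxy)phenyl]-2-[2-(trimethylsilyl)ethoxy]-1-[3,4,5-tris(benzyloxy)phenyl]propan-1-one | C[Si](C)(C)CCOC(Cc1c(Br)cc(OCc2ccccc2)cc1OCc1ccccc1)C(=O)c1cc(OCc2ccccc2)c(OCc2ccccc2)c(OCc2ccccc2)c1 | intermediate (not isolated)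
12 | 5,7-bis(benzyloxy)-2-[3,4,5-tris(benzyloxy)phenyl]-3-[2-(trimethylsilyl)ethoxy]-4H-chromene | C[Si](C)(C)CCOC1=C(c2cc(OCc3ccccc3)c(OCc3ccccc3)c(OCc3ccccc3)c2)Oc2cc(OCc3ccccc3)cc(OCc3ccccc3)c2C1 | intermediate
13 | tetrabutylammonium 5,7-bis(benzyloxy)-2-[3,4,5-tris(benzyloxy)phenyl]-4H-chromen-3-olate | CCCC[N+](CCCC)(CCCC)CCCC.[O-]C1=C(c2cc(OCc3ccccc3)c(OCc3ccccc3)c(OCc3ccccc3)c2)Oc2cc(OCc3ccccc3)cc(OCc3ccccc3)c2C1 | intermediate (not isolated)
14 | racemic 5,7-bis(benzyloxy)-2-[3,4,5-tris(benzyloxy)phenyl]chroman-3-one | O=C1Cc2c(OCc3ccccc3)cc(OCc3ccccc3)cc2OC1c1cc(OCc2ccccc2)c(OCc2ccccc2)c(OCc2ccccc2)c1 | intermediate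
15 | (2R,3R)-5,7-bis(benzyloxy)-2-[3,4,5-tris(benzyloxy)phenyl]chroman-3-ol | O[C@@H]1Cc2c(OCc3ccccc3)cc(OCc3ccccc3)cc2O[C@@H]1c1cc(OCc2ccccc2)c(OCc2ccccc2)c(OCc2ccccc2)c1 | intermediate
16 | (2R,3R)-5,7-bis(benzyloxy)-2-[3,4,5-tris(benzyloxy)phenyl]chroman-3-yl 3,4,5-tris(benzyloxy)benzoate | O=C(O[C@@H]1Cc2c(OCc3ccccc3)cc(OCc3ccccc3)cc2O[C@@H]1c1cc(OCc2ccccc2)c(OCc2ccccc2)c(OCc2ccccc2)c1)c1cc(OCc2ccccc2)c(OCc2ccccc2)c(OCc2ccccc2)c1 | intermediate
17 | (+)-catechin, (2R,3S)-2-(3,4-dihydroxyphenyl)chromane-3,5,7-triol | C1c2c(O)cc(O)cc2O[C@H](c2ccc(O)c(O)c2)[C@H]1O | starting material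
18 | (2R,3S)-5,7-bis(benzyloxy)-2-[3,4-bis(benzyloxy)phenyl]chroman-3-ol | C1c2c(OCc3ccccc3)cc(OCc3ccccc3)cc2O[C@H](c2ccc(OCc3ccccc3)c(OCc3ccccc3)c2)[C@H]1O | intermediate
19 | (2R,3S,4S)-5,7-bis(benzyloxy)-2-[3,4-bis(benzyloxy)phenyl]-4-(2-ethoxyethoxy)chroman-3-ol | CCOCCO[C@H]1c2c(OCc3ccccc3)cc(OCc3ccccc3)cc2O[C@H](c2ccc(OCc3ccccc3)c(OCc3ccccc3)c2)[C@H]1O | intermediate
20 | dodeca-O-benzyl catechin-(4α→8)-epigallocatechin 3-O-gallate (all twelve phenols as benzyl ethers, upper C3 hydroxyl free) | O=C(O[C@@H]1Cc2c(OCc3ccccc3)cc(OCc3ccccc3)c([C@@H]3c4c(OCc5ccccc5)cc(OCc5ccccc5)cc4O[C@H](c4ccc(OCc5ccccc5)c(OCc5ccccc5)c4)[C@H]3O)c2O[C@@H]1c1cc(OCc2ccccc2)c(OCc2ccccc2)c(OCc2ccccc2)c1)c1cc(OCc2ccccc2)c(OCc2ccccc2)c(OCc2ccccc2)c1 | intermediate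
21 | catechin-(4α→8)-epigallocatechin 3-O-gallate, (2R,3R)-8-[(2R,3S,4S)-2-(3,4-dihydroxyphenyl)-3,5,7-trihydroxychroman-4-yl]-5,7-dihydroxy-2-(3,4,5-trihydroxyphenyl)chroman-3-yl 3,4,5-trihydroxybenzoate | O=C(O[C@@H]1Cc2c(O)cc(O)c([C@@H]3c4c(O)cc(O)cc4O[C@H](c4ccc(O)c(O)c4)[C@H]3O)c2O[C@@H]1c1cc(O)c(O)c(O)c1)c1cc(O)c(O)c(O)c1 | target

**Totals and risks**

Total step count: 14. Longest linear sequence: 10 steps (steps 1, 2, 3, 4, 7, 8, 9, 10, 13, 14).

Steps most likely to fail:

1. Step 7 (Proposed new method). The enolate may be benzylated on oxygen or twice on carbon, and the copper-mediated O-arylation of the hindered tetrasubstituted enolate may stall with proto-debromination. The fallback uses known chemistry and makes the two bonds separately. It sets out from 10 and 4: Claisen–Schmidt condensation (KOH, EtOH/THF, rt) should give (Z)-3-[2-bromo-4,6-bis(benzyloxy)phenyl]-2-[2-(trimethylsilyl)ethoxy]-1-[3,4,5-tris(benzyloxy)phenyl]prop-2-en-1-one F1. Conjugate reduction with [CuH(PPh3)]6 (toluene, rt), which leaves the aryl bromide and benzyl ethers alone, gives 11, now isolated. Intramolecular ketone-enolate O-arylation with zerovalent palladium (Pd2(dba)3, DPEphos, Cs2CO3, toluene, 100 °C) then returns to the route at 12.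

2. Step 9. C2 epimerisation may be slow relative to reduction, or the catalyst may discriminate the faces poorly, giving low enantiomeric purity or cis/trans mixtures; ketone 14 may also degrade during a slow reaction. The fallback sets out from 14: reduction with LiBH(s-Bu)3 (THF, −78 °C), which attacks anti to ring E, should give the racemic cis alcohol F2. Acylation with (1S)-camphanic chloride (pyridine, DMAP, CH2Cl2) gives the diastereomeric camphanates of the (2R,3R) alcohol F3 and of the (2S,3S) alcohol F4, which are separated by crystallisation or chromatography. Methanolysis of F3 (K2CO3, MeOH/THF) returns to the route at 15.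

3. Step 13. Facial selectivity at the C4 cation may be incomplete (4β epimer), and attack at C6 of ring D or over-alkylation to trimers may compete. The fallback sets out from 19 and adds a participating ester that is removable next to the gallate: esterification with levulinic acid (DCC, DMAP, CH2Cl2) gives the 3-O-levulinoyl electrophile F5. TMSOTf-mediated coupling of F5 with 16 (CH2Cl2, −78 °C), in which the C3 ester bridges the β face of the cation and directs attack to the α face, gives the 3-O-levulinoyl protected dimer F6. Selective delevulinoylation (H2NNH2·AcOH, pyridine/AcOH, rt) returns to the route at 20.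

**Further compounds**

F1 | step 7 | (Z)-3-[2-bromo-4,6-bis(benzyloxy)phenyl]-2-[2-(trimethylsilyl)ethoxy]-1-[3,4,5-tris(benzyloxy)phenyl]prop-2-en-1-one | C[Si](C)(C)CCO/C(=C\c1c(Br)cc(OCc2ccccc2)cc1OCc1ccccc1)C(=O)c1cc(OCc2ccccc2)c(OCc2ccccc2)c(OCc2ccccc2)c1
F2 | step 9 | racemic cis-5,7-bis(benzyloxy)-2-[3,4,5-tris(benzyloxy)phenyl]chroman-3-ol (both enantiomers shown) | O[C@@H]1Cc2c(OCc3ccccc3)cc(OCc3ccccc3)cc2O[C@@H]1c1cc(OCc2ccccc2)c(OCc2ccccc2)c(OCc2ccccc2)c1.O[C@H]1Cc2c(OCc3ccccc3)cc(OCc3ccccc3)cc2O[C@H]1c1cc(OCc2ccccc2)c(OCc2ccccc2)c(OCc2ccccc2)c1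
F3 | step 9 | (2R,3R)-5,7-bis(benzyloxy)-2-[3,4,5-tris(benzyloxy)phenyl]chroman-3-yl (1S)-camphanate | O=C(O[C@@H]1Cc2c(OCc3ccccc3)cc(OCc3ccccc3)cc2O[C@@H]1c1cc(OCc2ccccc2)c(OCc2ccccc2)c(OCc2ccccc2)c1)[C@@]12CC[C@@](C)(C(=O)O1)C2(C)C
F4 | step 9 | (2S,3S)-5,7-bis(benzyloxy)-2-[3,4,5-tris(benzyloxy)phenyl]chroman-3-yl (1S)-camphanate | O=C(O[C@H]1Cc2c(OCc3ccccc3)cc(OCc3ccccc3)cc2O[C@H]1c1cc(OCc2ccccc2)c(OCc2ccccc2)c(OCc2ccccc2)c1)[C@@]12CC[C@@](C)(C(=O)O1)C2(C)C
F5 | step 13 | (2R,3S,4S)-5,7-bis(benzyloxy)-2-[3,4-bis(benzyloxy)phenyl]-4-(2-ethoxyethoxy)chroman-3-yl 4-oxopentanoate | CCOCCO[C@H]1c2c(OCc3ccccc3)cc(OCc3ccccc3)cc2O[C@H](c2ccc(OCc3ccccc3)c(OCc3ccccc3)c2)[C@H]1OC(=O)CCC(C)=O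
F6 | step 13 | dodeca-O-benzyl catechin-(4α→8)-epigallocatechin 3-O-gallate with the upper C3 hydroxyl as 4-oxopentanoate | O=C(O[C@@H]1Cc2c(OCc3ccccc3)cc(OCc3ccccc3)c([C@@H]3c4c(OCc5ccccc5)cc(OCc5ccccc5)cc4O[C@H](c4ccc(OCc5ccccc5)c(OCc5ccccc5)c4)[C@H]3OC(=O)CCC(C)=O)c2O[C@@H]1c1cc(OCc2ccccc2)c(OCc2ccccc2)c(OCc2ccccc2)c1)c1cc(OCc2ccccc2)c(OCc2ccccc2)c(OCc2ccccc2)c1
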